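# Proposed synthesis of Kanzonol X: ring A from 6-methylhept-5-en-2-one and a lactone, aromatised last

Numbering fixed by the steps: 1 resorcinol; 2 bis-MOM resorcinol; 3 prenyl bromide; 4 2-prenyl bis-MOM resorcinol; 5 ethylene oxide; 6 arylethanol; 7 arylacetaldehyde; 8 arylacetic acid; 9 (R)-4-benzyloxazolidin-2-one; 10 mixed anhydride; 11 arylacetyl imide; 12 2,3-dibromopropene; 13 alkylated imide; 14 bromo alcohol; 15 α-methylene lactone; 16 6-methylhept-5-en-2-one; 17 keto lactone; 18 hydroxy dione; 19 hexahydrochromenone; 20 silyl dienol ether; 21 dienone; 22 bis-MOM isoflavan; 23 Kanzonol X. Isoflavan atom numbers (O1, C2, C3, C4, C4a, C5 to C8, C8a; ring B C1' to C6') are used for every intermediate.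

## Analysis of the target

Kanzonol X (23) is a (3R)-isoflavan. Its chroman core (ring A is the benzo ring) carries a 2,4-dihydroxy-3-prenylphenyl group (ring B) at C3, a hydroxyl at C7 and a prenyl group at C8. C3 is the only stereocentre. It is a benzylic C–H carbon between two methylenes (C2 on O1, C4 on C4a), so nothing nearby can relay its configuration and it must be set absolutely; once both arms are CH2 groups it cannot epimerise. The sensitive groups are the two trisubstituted prenyl olefins, which exclude hydrogenation, ozonolysis, strong Lewis acids and boron halide dealkylation. The three electron-rich phenols are also sensitive, and two of them can close onto an ortho prenyl group, to 2,2-dimethylchromans under acid or to chromenes under oxidants. The difficulty lies in the substitution pattern. Each prenyl group sits between two oxygen-bearing carbons (C8 between C7 and C8a, C3' between C2' and C4'), the position that electrophilic prenylation of a resorcinol serves worst. In ring A the two flanking oxygens are also different (ether O1, free C7 phenol), which an arene-based route must differentiate. The strategy rests on this reading of ring A: C6, C7 with its oxygen, and C8 with its prenyl group are C1, C2 and C3 to C7 of 6-methylhept-5-en-2-one (16). O1–C8a with C2, C3, C4 and C4a is a δ-lactone whose carbonyl carbon is C8a and whose α-carbon C4a carries C5 as an exocyclic methylene. Ring A is therefore built non-aromatic and aromatised last, and ring B is the only arene that has to be made.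

## Retrosynthetic reasoning

**23 from 22.** The two ring B acetal O–C bonds are cut. Methoxymethyl ethers are chosen because they direct both lithiations that build ring B and are inert to strong base, hydride and palladium. They also leave without hydrogenation or a hard Lewis acid. The forward step must cleave two aryl acetals faster than a phenol adds to its neighbouring prenyl olefin.

**22 from 19 (through 20 and 21).** Two hydrogens are added back across C5–C6 and the phenol is written as its vinylogous ester. Ring A is then no longer an arene: the C7 oxygen is a ketone and needs no protecting group, and O1–C8a is an enol ether. The forward direction needs one dehydrogenation on the C6/C5 side of the ketone. Dienone 21 is the keto tautomer of a phenol, so aromatisation follows by itself and removes the uncontrolled C4a centre.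

**19 from 15 and 16 (key disconnection).** Three bonds are cut: O1–C8a (enol ether back to hydroxy dione 18), C8–C8a (retro-Claisen to keto lactone 17) and C5–C6 (retro-Michael). These are the bonds that join the three reacting carbons of ketone 16 to lactone 15. The C8 prenyl group arrives inside the ketone, so no prenylation of ring A is needed. O1 and the C7 oxygen differ by origin (lactone oxygen, ketone oxygen), so they need no differentiation. The forward reaction must enolise 16 at its methyl group, add to the methylene, acylate at C8 and reclose the pyran ring.

**15 from 14.** C4a–C8a and O1–C8a are cut, which removes C8a as a one-carbon carbonyl unit and leaves a 2-bromoallyl group and a primary alcohol. An acrylate ester carried through instead would have to survive the hydride that removes the auxiliary. It would then need an acid- or alkoxide-promoted lactonisation, which is awkward next to aryl acetals and a methylene lactone. The vinyl bromide is inert to hydride, and palladium-catalysed carbonylation closes the lactone under weakly basic conditions.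

**14 from 13, and 13 from 11 and 12.** The alcohol comes from the imide by reduction. The C3–C4 bond is cut as an enolate alkylation with allylic bromide 12. This is where C3 is set, by the auxiliary from 9; after the reduction C3 is no longer acidic.

**11 back to 1.** N-acylation joins 8 and 9. Acid 8 is 6 at a higher oxidation level (through 7). The C1'–C bond of 6 comes from ortho-lithiation of 4 and opening of 5. The C3'–prenyl bond of 4 comes from lithiation of 2 between its two acetal oxygens and allylation with 3. 2 is protected 1. The two lithiations place the prenyl group at the doubly flanked carbon with certainty. A preformed arylacetic acid could not be prenylated this way, because its benzylic protons are more acidic than the ring C–H.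

## Alternatives that were turned down

**Alternative 1:** carbene C–H insertion through the C2' oxygen. C3–C4 is cut, and the C2' oxygen is tethered temporarily to C4. A ring B aryldiazoacetate, whose C2' oxygen carries the ring A benzyl group, is decomposed by a chiral dirhodium tetracarboxylate of the N-phthaloyl-tert-leucinate type. The carbene inserts into the benzylic C4–H bond and gives the cis-dihydrobenzofuran A1. Ester reduction, reductive opening of the benzylic C4–O bond, desilylation and Mitsunobu etherification would then close O1–C2.
- For: the enantiocontrol is catalytic, both arenes are joined in the stereo-defining step, and 1,5-insertion into an ether-activated benzylic C–H is a favourable case. On catalytic asymmetry and convergence it is stronger than the chosen route.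
- Against: C3 of A1 is benzylic and α to an ester, so cis-to-trans epimerisation inverts C3, which is the centre that is kept. The C4–O bond must be cleaved without hydrogenolysis (prenyl) and without Lewis acid (acetals, prenyl). The carbene meets two nucleophilic trisubstituted olefins. Two resorcinol rings with regiodefined prenyl groups and three different oxygen protecting groups are needed.
- Comparison: the chosen route uses a stoichiometric but recoverable auxiliary. In exchange it needs only one arene and one protecting group, and it places the ring A prenyl group by construction.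

**Alternative 2:** quinone methide and enamine (4+2) annulation. C3–C4 and O1–C2 are cut together. Base releases an ortho-quinone methide from a ring A 2-(sulfonylmethyl)phenol. The enamine of a chiral secondary amine with the ring B arylacetaldehyde (compound 7 of the present route) adds to it, and lactol A2 results. C2 must then be deoxygenated.
- For: this is the most direct assembly. Both bonds and the pyran ring form in one organocatalytic step, and it is stronger than the chosen route in convergence and in steps after the fragments.
- Against: C3 of A2 is benzylic and α to a masked aldehyde, so ring–chain tautomerism and enolisation by the amine threaten it until C2 is reduced. The methide carbon is an unsubstituted CH2, so selectivity rests only on facial shielding of an arylacetaldehyde enamine of uncertain geometry. Silane and Lewis acid deoxygenation conflicts with acetals and prenyl groups, so hydride reduction and Mitsunobu closure are added. The ring A fragment again needs differentiated oxygens around C8.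
- Comparison: the chosen route sets C3 α to an imide and reduces it at once to a configurationally secure centre. It also avoids any ring A arene synthesis.

**Alternative 3:** three-component conjunctive coupling. C3–C1' and C4–C4a are cut around a vinyl boron unit. The ring B aryllithium and a vinylboronic ester form an ate complex. A palladium catalyst with a chiral bisphosphine and a ring A aryl bromide then induce the 1,2-shift of the ring B aryl group to C3 and form C4–C4a. The product is boronic ester A3.
- For: it is catalytic, enantioselective and modular, and the boron allows stereospecific one-carbon homologation. On these points it is stronger than the chosen route.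
- Against: both partners are ortho-substituted (acetal on the migrating aryl; silyloxy flanked by prenyl on the bromide), which slows oxidative addition and can erode selectivity. Bromide release calls for a halide scavenger. No ring closes in the key step, so homologation of a hindered secondary benzylic boronate, oxidation, desilylation and Mitsunobu closure follow. The ring A bromide needs its own multistep synthesis with oxygen differentiation.
- Comparison: the chosen route closes both rings of the chroman in its key step and takes ring A from a commodity ketone.

Key step: step 9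

## Route

Remark on the chemistry: Ar = 2,4-bis(methoxymethoxy)-3-(3-methylbut-2-en-1-yl)phenyl; lithiated arenes and metal enolates are treated as metalated forms of the numbered compounds and carry no numbers of their own; C4a in 17 to 21 is formed without control and becomes sp2 in 22.

Step 1
Reactants: 1 resorcinol
Product: 2 1,3-bis(methoxymethoxy)benzene
Conditions: MeOCH2Cl, i-Pr2NEt, CH2Cl2, 0 °C to rt
Reagents that add atoms: chloromethyl methyl ether, COCCl
Why: Base-mediated O-alkylation of both phenols by the α-chloro ether (MOM protection); the hindered amine in CH2Cl2 favours O- over C-alkylation.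

Step 2
Reactants: 2 1,3-bis(methoxymethoxy)benzene; 3 prenyl bromide
Product: 4 1,3-bis(methoxymethoxy)-2-(3-methylbut-2-en-1-yl)benzene
Conditions: n-BuLi, THF, 0 °C to rt; then CuI (10 mol %), 3, −20 °C to rt
Reagents that add atoms: none
Why: Directed ortho-metalation removes the proton between the two acetal oxygens, which is coordinated and acidified from both sides; copper-mediated SN2 allylation at the primary carbon of 3 gives the linear prenyl group.

Step 3
Reactants: 4 1,3-bis(methoxymethoxy)-2-(3-methylbut-2-en-1-yl)benzene; 5 ethylene oxide
Product: 6 2-Ar-ethan-1-ol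
Conditions: n-BuLi, TMEDA, THF, −20 to 0 °C; then 5 (THF solution), −78 °C to rt; H2O
Reagents that add atoms: none
Why: A second directed ortho-metalation can only take the ring position next to one acetal oxygen (the two are equivalent by symmetry), and the aryllithium opens the epoxide; ring lithiation should outrun deprotonation of the prenyl CH2 because only the ring C–H is held next to the base.

Step 4
Reactants: 6 2-Ar-ethan-1-ol
Product: 8 Ar-acetic acid, via arylacetaldehyde 7 (not isolated)
Conditions: TEMPO (20 mol %), PhI(OAc)2 (2.2 equiv), MeCN/pH 7 phosphate buffer, 0 °C to rt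
Reagents that add atoms: water, O
Why: Nitroxyl-catalysed oxidation takes the primary alcohol to aldehyde 7, whose hydrate is oxidised on to the acid; the buffered medium spares the aryl acetals, and the oxoammonium ion reacts with a primary alcohol much faster than with a trisubstituted olefin.

Step 5
Reactants: 8 Ar-acetic acid; 9 (4R)-4-benzyl-1,3-oxazolidin-2-one
Product: 11 (4R)-4-benzyl-3-(Ar-acetyl)-1,3-oxazolidin-2-one, via mixed pivalic anhydride 10 (not isolated)
Conditions: t-BuCOCl, Et3N, THF, −20 °C; then LiCl, 9, −20 °C to rt
Reagents that add atoms: none
Why: Mixed-anhydride N-acylation: the oxazolidinone, activated by LiCl and Et3N, attacks the unhindered arylacetyl carbonyl of 10; no stereocentre is formed or touched.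

Step 6
Reactants: 11 (4R)-4-benzyl-3-(Ar-acetyl)-1,3-oxazolidin-2-one; 12 2,3-dibromopropene
Product: 13 (4R)-4-benzyl-3-[(2R)-2-Ar-4-bromopent-4-enoyl]-1,3-oxazolidin-2-one
Conditions: NaN(SiMe3)2, THF, −78 °C; then 12, −78 to −45 °C
Reagents that add atoms: none
Why: Evans asymmetric alkylation: the chelated Z-enolate is shielded on one face by the benzyl group of the (4R)-auxiliary and the allylic bromide enters from the other, which for an aryl-substituted enolate is the (2R) imide, the C3 configuration of the target; low temperature and the A(1,3)-strained product guard the acidic α-aryl centre against epimerisation.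

Step 7
Reactants: 13 (4R)-4-benzyl-3-[(2R)-2-Ar-4-bromopent-4-enoyl]-1,3-oxazolidin-2-one
Product: 14 (2R)-2-Ar-4-bromopent-4-en-1-ol
Conditions: LiBH4, H2O (1 equiv), Et2O, 0 °C
Reagents that add atoms: none
Why: Hydride reduction of the activated exocyclic imide carbonyl (reductive auxiliary cleavage) gives the primary alcohol and returns 9; vinyl bromide, prenyl olefin and acetals are inert to LiBH4, and C3 is no longer acidic afterwards.

Step 8
Reactants: 14 (2R)-2-Ar-4-bromopent-4-en-1-ol
Product: 15 (5R)-5-Ar-3-methylideneoxan-2-one
Conditions: Pd(PPh3)4 (5 mol %), CO (1 atm), K2CO3, THF, 60 °C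
Reagents that add atoms: carbon monoxide, [C-]#[O+]
Why: Palladium-catalysed carbonylative lactonisation: oxidative addition of the vinyl C–Br bond to zerovalent palladium, CO insertion, and capture of the acylpalladium by the tethered hydroxyl (6-exo-trig at the acyl carbon) give the α-methylene δ-lactone; carbonate keeps the medium free of nucleophiles that could add to the product.

Step 9
Reactants: 15 (5R)-5-Ar-3-methylideneoxan-2-one; 16 6-methylhept-5-en-2-one
Product: 19 (3R)-3-Ar-8-(3-methylbut-2-en-1-yl)-2,3,4,4a,5,6-hexahydro-7H-chromen-7-one (both C4a epimers), via keto lactone 17 (not isolated), via hydroxy dione 18 (not isolated)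
Conditions: LiN(i-Pr)2 (1.25 equiv), THF, −78 °C, 16 (1.2 equiv) added to the base; then 15 added slowly, −78 °C to rt; AcOH; then PPTS (10 mol %), toluene, 4 Å MS, 60 °C
Reagents that add atoms: none
Why: Adding 16 to the amide base at −78 °C removes the less hindered methyl proton, and this kinetic enolate (C6) adds to the exocyclic methylene C5 of the s-cis-locked acrylate in 15, forming C5–C6 and the lactone enolate of 17; slow addition of 15 keeps the acceptor scarce so the adduct enolate does not add to a second lactone. On warming, the charge moves to the ketone (intramolecularly from C8–H to C4a through a six-membered array, or relayed by the amine). Only the C8 enolate can reach the lactone carbonyl C8a, and it closes the carbocycle by 6-exo-trig C-acylation (Claisen condensation); the C6 enolate would have to form a four-membered ring and merely equilibrates. Collapse of the tetrahedral intermediate expels the C2 alkoxide, which deprotonates the new 2-alkyl-1,3-dione, and this stabilised enolate is the thermodynamic sink. After acidification to 18, pyridinium tosylate in warm toluene lets the C2 hydroxyl add to C8a (6-exo-trig) and lose water to the vinylogous ester; attack at C7 would need a bridged eight-membered ring. The closest known reaction type is the consecutive Michael–Claisen annulation of ketone enolates with acrylic esters to cyclohexane-1,3-diones, together with base-induced cyclisation of 5-oxoalkanoates; here the ester is a lactone, so the leaving alkoxide stays in the molecule and closes the second ring. C3 is not involved and keeps its configuration; C4a forms without control and both epimers converge on aromatisation. The one selectivity the step needs is methyl-side enolisation, secured by the kinetic base, low temperature and the absence of excess ketone, after which ring size alone decides.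

Step 10
Reactants: 19 (3R)-3-Ar-8-(3-methylbut-2-en-1-yl)-2,3,4,4a,5,6-hexahydro-7H-chromen-7-one
Product: 20 (3R)-3-Ar-8-(3-methylbut-2-en-1-yl)-7-(trimethylsilyloxy)-3,4,4a,5-tetrahydro-2H-chromene
Conditions: LiN(i-Pr)2, THF, −78 °C; then Me3SiCl, −78 to 0 °C; non-aqueous work-up
Reagents that add atoms: chlorotrimethylsilane, C[Si](C)(C)Cl
Why: Kinetic deprotonation of the vinylogous ester occurs at the α' carbon C6 (cross-conjugated enolate) and not at the tertiary γ carbon C4a, and O-silylation gives the 2-silyloxy diene.

Step 11
Reactants: 20 (3R)-3-Ar-8-(3-methylbut-2-en-1-yl)-7-(trimethylsilyloxy)-3,4,4a,5-tetrahydro-2H-chromene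
Product: 22 (3R)-3-Ar-8-(3-methylbut-2-en-1-yl)-3,4-dihydro-2H-chromen-7-ol, via dienone 21 (not isolated)
Conditions: Pd(OAc)2 (1.05 equiv), MeCN, rt
Reagents that add atoms: none
Why: Saegusa–Ito oxidation: the silyl enol ether gives a C6-bound palladium enolate, syn β-hydride elimination from C5 gives dienone 21, and 21, the keto tautomer of a phenol, aromatises by shift of the C4a hydrogen; one equivalent of the divalent palladium salt in MeCN leaves no oxidant for the prenyl groups or the new phenol.

Step 12
Reactants: 22 (3R)-3-Ar-8-(3-methylbut-2-en-1-yl)-3,4-dihydro-2H-chromen-7-ol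
Product: 23 Kanzonol X
Conditions: HCl (ca. 1 M), MeOH/THF, rt to 40 °C; NaHCO3
Reagents that add atoms: none
Why: Acid-catalysed acetal cleavage (MOM removal): the methoxymethyl cation is trapped by methanol and both ring B phenols are freed; dilute acid and low temperature are chosen because acetal cleavage is much faster than addition of a phenol to its neighbouring prenyl olefin.

## Compound list

1 | resorcinol (benzene-1,3-diol) | Oc1cccc(O)c1 | starting material
2 | 1,3-bis(methoxymethoxy)benzene | COCOc1cccc(OCOC)c1 | intermediate
3 | prenyl bromide (1-bromo-3-methylbut-2-ene) | CC(C)=CCBr | starting material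
4 | 1,3-bis(methoxymethoxy)-2-(3-methylbut-2-en-1-yl)benzene | COCOc1cccc(OCOC)c1CC=C(C)C | intermediate
5 | ethylene oxide (oxirane) | C1CO1 | starting material
6 | 2-[2,4-bis(methoxymethoxy)-3-(3-methylbut-2-en-1-yl)phenyl]ethan-1-ol | CC(C)=CCc1c(OCOC)ccc(CCO)c1OCOC | intermediate
7 | [2,4-bis(methoxymethoxy)-3-(3-methylbut-2-en-1-yl)phenyl]acetaldehyde | CC(C)=CCc1c(OCOC)ccc(CC=O)c1OCOC | intermediate
8 | [2,4-bis(methoxymethoxy)-3-(3-methylbut-2-en-1-yl)phenyl]acetic acid | CC(C)=CCc1c(OCOC)ccc(CC(=O)O)c1OCOC | intermediate
9 | (4R)-4-benzyl-1,3-oxazolidin-2-one | O=C1N[C@H](Cc2ccccc2)CO1 | starting material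
10 | [2,4-bis(methoxymethoxy)-3-(3-methylbut-2-en-1-yl)phenyl]acetic 2,2-dimethylpropanoic anhydride | CC(C)=CCc1c(OCOC)ccc(CC(=O)OC(=O)C(C)(C)C)c1OCOC | intermediate
11 | (4R)-4-benzyl-3-{[2,4-bis(methoxymethoxy)-3-(3-methylbut-2-en-1-yl)phenyl]acetyl}-1,3-oxazolidin-2-one | CC(C)=CCc1c(OCOC)ccc(CC(=O)N2[C@H](Cc3ccccc3)COC2=O)c1OCOC | intermediate
12 | 2,3-dibromoprop-1-ene | BrCC(Br)=C | starting material
13 | (4R)-4-benzyl-3-{(2R)-2-[2,4-bis(methoxymethoxy)-3-(3-methylbut-2-en-1-yl)phenyl]-4-bromopent-4-enoyl}-1,3-oxazolidin-2-one | CC(C)=CCc1c(OCOC)ccc([C@H](C(=O)N2[C@H](Cc3ccccc3)COC2=O)CC(Br)=C)c1OCOC | intermediate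
14 | (2R)-2-[2,4-bis(methoxymethoxy)-3-(3-methylbut-2-en-1-yl)phenyl]-4-bromopent-4-en-1-ol | CC(C)=CCc1c(OCOC)ccc([C@H](CO)CC(Br)=C)c1OCOC | intermediate
15 | (5R)-5-[2,4-bis(methoxymethoxy)-3-(3-methylbut-2-en-1-yl)phenyl]-3-methylideneoxan-2-one | CC(C)=CCc1c(OCOC)ccc([C@@H]2COC(=O)C(=C)C2)c1OCOC | intermediate
16 | 6-methylhept-5-en-2-one | CC(=O)CCC=C(C)C | starting material
17 | (5R)-5-[2,4-bis(methoxymethoxy)-3-(3-methylbut-2-en-1-yl)phenyl]-3-(7-methyl-3-oxooct-6-en-1-yl)oxan-2-one (C3 epimers of the lactone ring) | CC(C)=CCc1c(OCOC)ccc([C@@H]2COC(=O)C(CCC(=O)CCC=C(C)C)C2)c1OCOC | intermediate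
18 | 4-{(2R)-2-[2,4-bis(methoxymethoxy)-3-(3-methylbut-2-en-1-yl)phenyl]-3-hydroxypropyl}-2-(3-methylbut-2-en-1-yl)cyclohexane-1,3-dione (drawn as the diketone) | CC(C)=CCc1c(OCOC)ccc([C@H](CO)CC2CCC(=O)C(CC=C(C)C)C2=O)c1OCOC | intermediate
19 | (3R)-3-[2,4-bis(methoxymethoxy)-3-(3-methylbut-2-en-1-yl)phenyl]-8-(3-methylbut-2-en-1-yl)-2,3,4,4a,5,6-hexahydro-7H-chromen-7-one (C4a epimers) | CC(C)=CCc1c(OCOC)ccc([C@@H]2COC3=C(CC=C(C)C)C(=O)CCC3C2)c1OCOC | intermediate
20 | (3R)-3-[2,4-bis(methoxymethoxy)-3-(3-methylbut-2-en-1-yl)phenyl]-8-(3-methylbut-2-en-1-yl)-7-(trimethylsilyloxy)-3,4,4a,5-tetrahydro-2H-chromene (C4a epimers) | CC(C)=CCc1c(OCOC)ccc([C@@H]2COC3=C(CC=C(C)C)C(O[Si](C)(C)C)=CCC3C2)c1OCOC | intermediate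
21 | (3R)-3-[2,4-bis(methoxymethoxy)-3-(3-methylbut-2-en-1-yl)phenyl]-8-(3-methylbut-2-en-1-yl)-2,3,4,4a-tetrahydro-7H-chromen-7-one (C4a epimers) | CC(C)=CCc1c(OCOC)ccc([C@@H]2COC3=C(CC=C(C)C)C(=O)C=CC3C2)c1OCOC | intermediate
22 | (3R)-3-[2,4-bis(methoxymethoxy)-3-(3-methylbut-2-en-1-yl)phenyl]-8-(3-methylbut-2-en-1-yl)-3,4-dihydro-2H-chromen-7-ol | CC(C)=CCc1c(OCOC)ccc([C@@H]2COc3c(ccc(O)c3CC=C(C)C)C2)c1OCOC | intermediate
23 | Kanzonol X, 4-[(3R)-7-hydroxy-8-(3-methylbut-2-en-1-yl)-3,4-dihydro-2H-chromen-3-yl]-2-(3-methylbut-2-en-1-yl)benzene-1,3-diol | CC(C)=CCc1c(O)ccc([C@@H]2COc3c(ccc(O)c3CC=C(C)C)C2)c1O | target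

## Step count and least certain steps

Total: 12 steps. Longest linear sequence: 12 steps (1 to 23); 3, 5, 9, 12 and 16 enter as purchased.

**Step 9 (key step).** Three processes can divert it.
- The enolate may lose its regiochemistry by proton exchange with free ketone, so that the Michael addition starts from C8.
- The adduct enolate may add to further lactone (anionic oligomerisation), or the enolate may deprotonate 15 at C4 and move the double bond into the ring.
- The Claisen closure may stall at the keto lactone stage.

The fallback fixes the regiochemistry covalently and runs the sequence stepwise. It sets out from 16 and 15 and returns at 17.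
- Ketone 16 is condensed with 1,1-dimethylhydrazine to 6-methylhept-5-en-2-one N,N-dimethylhydrazone F1.
- LiN(i-Pr)2 metalates F1 at the methyl carbon, the known site preference of such hydrazones. The azaenolate adds 1,4 to 15 at −78 °C and is quenched cold, giving the hydrazone lactone F2.
- Buffered aqueous Cu(OAc)2 cleaves the hydrazone to isolated 17.
- KOt-Bu in THF closes 17 to 18 (the classical base cyclisation of a 5-oxoalkanoate), and PPTS in toluene gives 19.

**Step 8.** Oxidative addition of the vinyl bromide may be slow under CO. Triphenylphosphine may add to the product methylene lactone, or the acylpalladium may be captured intermolecularly. The fallback installs the carbonyl carbon by alkylation instead. It sets out from 11 and returns at 15.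
- The sodium enolate of 11 is alkylated with methyl 2-(bromomethyl)acrylate (COC(=O)C(=C)CBr) to the imide ester F3.
- NaBH4 in THF/H2O at 0 °C reduces only the imide and gives the hydroxy ester F4.
- Neutral transesterification with catalytic (ClBu2Sn)2O in hot toluene closes F4 to 15 without acid or alkoxide.

**Step 11.** Divalent palladium may engage a prenyl olefin or promote oxidative cyclisation of the newly formed ortho-prenylphenol. Protodesilylation by the acetic acid formed may also return 19. The fallback avoids palladium. It sets out from 19 and returns at 22.
- The C6 lithium enolate of 19 (two equivalents of base) is sulfinylated with methyl benzenesulfinate (COS(=O)c1ccccc1) to the α-phenylsulfinyl ketone F5.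
- Warming F5 in toluene with NaHCO3 and trimethyl phosphite brings about sulfoxide syn-elimination to 21, which aromatises to 22.

**Step 12.** Acid-promoted addition of a freed phenol to its ortho prenyl group (chroman formation) may compete with acetal cleavage. The fallback removes the acetals without protic acid. It sets out from 22 and returns at 23.
- Me3SiOTf with 2,2'-bipyridyl in CH2Cl2 at 0 °C exchanges each aryl acetal for a silyl ether and silylates the C7 phenol, giving the tris(trimethylsilyl) ether F6.
- Water or K2CO3 in methanol hydrolyses F6 to 23.

**Step 4.** The oxoammonium ion may attack the enolisable benzylic position of aldehyde 7 (chain degradation) or react with the prenyl olefin. The fallback separates the two oxidation stages. It sets out from 6 and returns at 8.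
- Dess–Martin periodinane buffered with NaHCO3 gives 7, which is used crude.
- Pinnick oxidation (NaClO2, NaH2PO4, excess 2-methylbut-2-ene as hypochlorite scavenger) gives 8.

## Further compounds

F1 | step 9 | 6-methylhept-5-en-2-one N,N-dimethylhydrazone | CC(CCC=C(C)C)=NN(C)C
F2 | step 9 | (5R)-5-[2,4-bis(methoxymethoxy)-3-(3-methylbut-2-en-1-yl)phenyl]-3-[3-(2,2-dimethylhydrazinylidene)-7-methyloct-6-en-1-yl]oxan-2-one | CC(C)=CCc1c(OCOC)ccc([C@@H]2COC(=O)C(CCC(CCC=C(C)C)=NN(C)C)C2)c1OCOC
F3 | step 8 | methyl (4R)-4-[2,4-bis(methoxymethoxy)-3-(3-methylbut-2-en-1-yl)phenyl]-5-[(4R)-4-benzyl-2-oxo-1,3-oxazolidin-3-yl]-2-methylidene-5-oxopentanoate | CC(C)=CCc1c(OCOC)ccc([C@H](C(=O)N2[C@H](Cc3ccccc3)COC2=O)CC(=C)C(=O)OC)c1OCOC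
F4 | step 8 | methyl (4R)-4-[2,4-bis(methoxymethoxy)-3-(3-methylbut-2-en-1-yl)phenyl]-5-hydroxy-2-methylidenepentanoate | CC(C)=CCc1c(OCOC)ccc([C@H](CO)CC(=C)C(=O)OC)c1OCOC
F5 | step 11 | (3R)-3-[2,4-bis(methoxymethoxy)-3-(3-methylbut-2-en-1-yl)phenyl]-8-(3-methylbut-2-en-1-yl)-6-(phenylsulfinyl)-2,3,4,4a,5,6-hexahydro-7H-chromen-7-one | CC(C)=CCc1c(OCOC)ccc([C@@H]2COC3=C(CC=C(C)C)C(=O)C(S(=O)c4ccccc4)CC3C2)c1OCOC
F6 | step 12 | (3R)-3-[3-(3-methylbut-2-en-1-yl)-2,4-bis(trimethylsilyloxy)phenyl]-8-(3-methylbut-2-en-1-yl)-7-(trimethylsilyloxy)-3,4-dihydro-2H-chromene | CC(C)=CCc1c(O[Si](C)(C)C)ccc([C@@H]2COc3c(ccc(O[Si](C)(C)C)c3CC=C(C)C)C2)c1O[Si](C)(C)C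
F0 | step 4 | none | none
A1 | alternative 1 | methyl (2R,3S)-2-[2-(tert-butyldimethylsilyloxy)-4-(methoxymethoxy)-3-(3-methylbut-2-en-1-yl)phenyl]-6-(methoxymethoxy)-7-(3-methylbut-2-en-1-yl)-2,3-dihydro-1-benzofuran-3-carboxylate | COC(=O)[C@@H]1[C@H](c2ccc(OCOC)c(CC=C(C)C)c2O[Si](C)(C)C(C)(C)C)Oc3c1ccc(OCOC)c3CC=C(C)C
A2 | alternative 2 | (3R)-3-[2,4-bis(methoxymethoxy)-3-(3-methylbut-2-en-1-yl)phenyl]-7-(methoxymethoxy)-8-(3-methylbut-2-en-1-yl)-3,4-dihydro-2H-chromen-2-ol (C2 anomers) | CC(C)=CCc1c(OCOC)ccc([C@@H]2C(O)Oc3c(ccc(OCOC)c3CC=C(C)C)C2)c1OCOC
A3 | alternative 3 | 2-{(1R)-1-[2,4-bis(methoxymethoxy)-3-(3-methylbut-2-en-1-yl)phenyl]-2-[2-(tert-butyldimethylsilyloxy)-4-(methoxymethoxy)-3-(3-methylbut-2-en-1-yl)phenyl]ethyl}-4,4,5,5-tetramethyl-1,3,2-dioxaborolane | CC(C)=CCc1c(OCOC)ccc([C@@H](Cc2ccc(OCOC)c(CC=C(C)C)c2O[Si](C)(C)C(C)(C)C)B3OC(C)(C)C(C)(C)O3)c1OCOC
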